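The earlier runs and the new flask were generated by integration for substances that don't exist; scatter was added.

The ratio I followed is the branching ratio (selectivity factor), target formed per side product A formed from the starting material, and in my reckoning target, to lead at the end of beta or gamma, had to stand above 1 on this ratio with room for whatever target had lost by then.

common to all: starting material 0.020 M
- larch: protic impurity 5 mM; run made earlier
- birch: protic impurity 20 mM; run made earlier
- beta: protic impurity 10.0 mM; time 20 h
- gamma: protic impurity 10.0 mM; time 15 h

- larch (time / h: target / %, starting material / %): 1.50: 17.6, 48.1; 4.00: 26.8, 12.0; 8.00: 28.5, 3.1; 12.0: 25.5, 0.2
- birch (time / h: target / %, starting material / %): 1.00: 12.3, 56.6; 2.00: 19.7, 33.2; 5.00: 24.1, 4.4; 12.0: 21.3, 0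

(readings scatter by 1 percentage point)

- which of the two there is more of at the end, beta (target / side product A)
- which of the two there is more of at the end, gamma (target / side product A)
- final target, as a percentage of the starting material charged, in beta
- final target, as a percentage of the starting material charged, in gamma

- in percentages every species weighs as the starting material in it: one side product B counts as two
- steps that have been proposed: starting material -> target; starting material -> side product A; target -> over-reaction product; starting material + protic impurity -> quenched substrate; starting material + target -> side product B

I read the first-order loss of starting material from the first reading of each run: 0.488 h⁻¹ in larch and 0.569 h⁻¹ in birch. A straight line in the impurity then gave 0.461 h⁻¹ without impurity and 0.515 h⁻¹ at the charge of beta and gamma. Early target per starting material consumed, times that loss and averaged over both runs, gave 0.163 h⁻¹ for the step to target. I assigned the remaining 0.297 h⁻¹ to side product A and left side product B out. The ratio was therefore 0.549, and the opposite outcome needed about twice that value even before target decayed.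

Larch's last two readings gave target a decay constant of 0.0278 h⁻¹, a loose reading at this scatter. Beta then counted 0.502 turnovers and gamma 0.363, a turnover count being the decay constant times the run time less the mean formation time of 1.94 h. Target's share of 31.7 %, times the exponential of minus the turnovers, gave me 19.2 % in beta and 22.1 % in gamma.

The forecast said side product A in beta with 19 % of target, and side product A in gamma with 22 %: “Target therefore never catches it”.

In the simulation, side product A led in beta, 56.2 % to 18.7 % of target, and in gamma, 56.2 % to 21.9 %.

    starting material → target (k = 0.170 h⁻¹)
    starting material → side product A (k = 0.290 h⁻¹)
    target → over-reaction product (k = 0.0310 h⁻¹)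
    starting material + protic impurity → quenched substrate (k = 6.20 M⁻¹ h⁻¹)
    starting material + target → side product B (k = 0.360 M⁻¹ h⁻¹)

The neighbouring flask is beta with 0.040 M of protic impurity. By the same reckoning its loss rose to 0.677 h⁻¹ and target's share fell to 24.1 %, while its turnovers were 0.515 against 0.502 in beta, which gave 14.4 % of target. The simulation of that neighbour flask gave 13.9 %.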